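**Plan**

- Retrosynthesis first cuts N–H back to N–tosyl, C2–Br back to C2–H (directed metalation) and the C2=C3 unsaturation back to an indoline.
- It then cuts the two ring-forming bonds C3a–C7a and C6–C7, with CO2 restored across C3a and C6, to reach a 3,5-dibromo-2-pyrone carrying CH2CH2N(Ts)C≡CH on C6.
- Enabling feature: indole C3a, C4, C5 and C6 map onto pyrone C6, C5, C4 and C3, so the bromines on C4 and C6 flanking C5–H are the 5- and 3-bromines of the pyrone, and C7a and C7 are the two ynamide carbons.
- Forward order: the pyrone ring is made first (alkyne plus propiolic acid), then nitrogen is attached, the pyrone is dibrominated and the nitrogen is ethynylated. The benzene ring and the five-membered nitrogen ring then close together in one cycloaddition with loss of CO2, followed by dehydrogenation, C2 bromination and removal of the tosyl group.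
- Stereochemistry: the target is achiral and no stereocentre survives. Only regiochemistry has to be controlled, by the tether in the ring construction and by the sulfonyl group in the C2 metalation.

Key step: step 6

Assumption: phenyl[(trimethylsilyl)ethynyl]iodonium triflate, Ph3PAuNTf2 and TMPMgCl·LiCl solution (TMP = 2,2,6,6-tetramethylpiperidide) are taken as purchasable reagents.

**Route**

Step 1
Reactants: 1 4-bromobut-1-yne; 2 propiolic acid
Product: 3 6-(2-bromoethyl)-2H-pyran-2-one
Conditions: 1 (1.5 equiv), Ph3PAuNTf2 (5 mol %), CH2Cl2, rt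
Reagents that add atoms: none
Why: Cationic monovalent gold should add the acid across the terminal alkyne in the Markovnikov sense to an enol propiolate, whose enol carbon then attacks the gold-activated ynoate 6-endo-dig and loses a proton (known gold-catalysed alkyne/propiolic acid pyrone annulation, alkyne substituent on C6); the primary bromide is inert to the silver-free catalyst.

Step 2
Reactants: 3 6-(2-bromoethyl)-2H-pyran-2-one; 4 tert-butyl tosylcarbamate
Product: 5 tert-butyl N-[2-(2-oxo-2H-pyran-6-yl)ethyl]-N-tosylcarbamate
Conditions: K2CO3, Bu4NI (cat.), DMF, 40 °C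
Reagents that add atoms: none
Why: SN2 alkylation of the soft, weakly basic potassium salt of the acyl sulfonamide by the primary bromide, mild enough that E2 loss of HBr towards a vinylpyrone and attack on the lactone should not compete.

Step 3
Reactants: 5 tert-butyl N-[2-(2-oxo-2H-pyran-6-yl)ethyl]-N-tosylcarbamate
Product: 6 4-methyl-N-[2-(2-oxo-2H-pyran-6-yl)ethyl]benzenesulfonamide
Conditions: CF3CO2H, CH2Cl2, 0 °C → rt
Reagents that add atoms: none
Why: Acidolytic Boc cleavage with loss of isobutene and carbon dioxide, to which the pyrone and the sulfonamide are inert.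

Step 4
Reactants: 6 4-methyl-N-[2-(2-oxo-2H-pyran-6-yl)ethyl]benzenesulfonamide
Product: 7 N-[2-(3,5-dibromo-2-oxo-2H-pyran-6-yl)ethyl]-4-methylbenzenesulfonamide
Conditions: Br2 (2.2 equiv), NaOAc, AcOH, rt → 50 °C, dark; aq. Na2S2O3 work-up
Reagents that add atoms: bromine, BrBr
Why: Electrophilic bromination of an alkyl-2-pyrone goes to C3 and C5, the two ring carbons that carry the donor character of the ring oxygen and the 6-alkyl group, while the acetate buffer removes HBr and the deactivated tosyl arene is left alone.

Step 5
Reactants: 7 N-[2-(3,5-dibromo-2-oxo-2H-pyran-6-yl)ethyl]-4-methylbenzenesulfonamide; 8 phenyl[(trimethylsilyl)ethynyl]iodonium triflate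
Product: 11 N-[2-(3,5-dibromo-2-oxo-2H-pyran-6-yl)ethyl]-N-ethynyl-4-methylbenzenesulfonamide, via potassium sulfonamide 9 (not isolated), via silyl ynamide 10 (not isolated)
Conditions: KN(SiMe3)2 (1.05 equiv), toluene, −40 → 0 °C; 8, 0 °C → rt; then Bu4NF, AcOH, THF, 0 °C
Reagents that add atoms: none
Why: N-alkynylation of a sulfonamide anion with an alkynyl(phenyl)iodonium salt (conjugate addition, loss of iodobenzene to an alkylidene carbene, 1,2-silyl shift), followed by fluoride desilylation buffered with acetic acid so that the lactone never meets free base.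

Step 6
Reactants: 11 N-[2-(3,5-dibromo-2-oxo-2H-pyran-6-yl)ethyl]-N-ethynyl-4-methylbenzenesulfonamide
Product: 13 4,6-dibromo-1-tosylindoline, via bridged lactone 12 (not isolated)
Conditions: degassed toluene (0.01 M), BHT (10 mol %), 160 °C, sealed tube
Reagents that add atoms: none
Why: Heating should bring the ynamide triple bond across pyrone C6 and C3 in a concerted, thermally allowed [4+2] cycloaddition to the bridged 2-oxabicyclo[2.2.2]octadienone 12, which at this temperature loses carbon dioxide by retro-[4+2] and is aromatic at once because the dienophile is an alkyne. The closest known reaction type is the intramolecular Diels–Alder reaction of 2-pyrones with tethered alkynes followed by decarboxylation, together with thermal intramolecular [4+2] cycloadditions of N-sulfonyl ynamides that give indolines. The five-membered nitrogen ring closes through the C3a–C7a bond in the fused mode (5-exo with respect to the alkyne, the CH2–CH2–N tether joining diene terminus C6 to the proximal alkyne carbon), and the benzene ring closes through that bond and the C6–C7 bond and is unmasked by the cycloreversion. No stereocentre remains, since the two bridgehead centres of 12 vanish with the carbon dioxide. The selectivity needed is regiochemical (nitrogen on C7a beside C7–H, bromines on C4 and C6) and is enforced by the three-atom tether, which allows only this orientation although it runs against the polarity preference of the ynamide, hence the heat; the electron-poor dibromopyrone, high dilution and BHT should favour the intramolecular pathway over bimolecular addition and radical decay of the terminal ynamide.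

Step 7
Reactants: 13 4,6-dibromo-1-tosylindoline
Product: 14 4,6-dibromo-1-tosyl-1H-indole
Conditions: DDQ (3 equiv), chlorobenzene, 120 °C
Reagents that add atoms: none
Why: Quinone dehydrogenation of an N-sulfonyl indoline (hydride abstraction, then proton loss) driven by aromatisation of the pyrrole ring, with aryl bromides and the sulfonamide inert to DDQ.

Step 8
Reactants: 14 4,6-dibromo-1-tosyl-1H-indole
Product: 16 2,4,6-tribromo-1-tosyl-1H-indole, via indolylmagnesium chloride 15 (not isolated)
Conditions: TMPMgCl·LiCl (1.3 equiv), THF, 0 °C; then BrCCl2CCl2Br, 0 °C → rt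
Reagents that add atoms: 1,2-dibromo-1,1,2,2-tetrachloroethane, BrC(Cl)(Cl)C(Cl)(Cl)Br
Why: Sulfonyl-directed C2 magnesiation of an N-sulfonylindole by the hindered magnesium amide (directed metalation at the acidic C–H next to nitrogen) followed by bromine transfer; the magnesium base is chosen over a lithium amide because the arylmagnesium should not undergo halogen migration or aryne formation and the non-coordinated C5–H between the two bromines should stay untouched.

Step 9
Reactants: 16 2,4,6-tribromo-1-tosyl-1H-indole
Product: 17 2,4,6-tribromo-1H-indole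
Conditions: Cs2CO3 (3 equiv), THF/MeOH 2:1, rt
Reagents that add atoms: none
Why: Methoxide generated by Cs2CO3 cleaves the N–S bond of the electron-poor N-tosylindole (nucleophilic desulfonylation, the tribromoindolide being a good leaving group) under conditions too mild to displace the C2 bromine.

**Compound list**

1 | 4-bromobut-1-yne | BrCCC#C | starting material
2 | propiolic acid (prop-2-ynoic acid) | OC(=O)C#C | starting material
3 | 6-(2-bromoethyl)-2H-pyran-2-one | O=C1C=CC=C(CCBr)O1 | intermediate
4 | tert-butyl tosylcarbamate (tert-butyl N-(4-methylphenyl)sulfonylcarbamate) | Cc1ccc(cc1)S(=O)(=O)NC(=O)OC(C)(C)C | starting material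
5 | tert-butyl N-[2-(2-oxo-2H-pyran-6-yl)ethyl]-N-tosylcarbamate | CC(C)(C)OC(=O)N(CCC1=CC=CC(=O)O1)S(=O)(=O)c1ccc(C)cc1 | intermediate
6 | 4-methyl-N-[2-(2-oxo-2H-pyran-6-yl)ethyl]benzenesulfonamide | Cc1ccc(cc1)S(=O)(=O)NCCC1=CC=CC(=O)O1 | intermediate
7 | N-[2-(3,5-dibromo-2-oxo-2H-pyran-6-yl)ethyl]-4-methylbenzenesulfonamide | Cc1ccc(cc1)S(=O)(=O)NCCC1=C(Br)C=C(Br)C(=O)O1 | intermediate
8 | phenyl[(trimethylsilyl)ethynyl]iodonium trifluoromethanesulfonate | C[Si](C)(C)C#C[I+]c1ccccc1.[O-]S(=O)(=O)C(F)(F)F | starting material
9 | potassium salt of sulfonamide 7 (N-potassio derivative) | [K+].Cc1ccc(cc1)S(=O)(=O)[N-]CCC1=C(Br)C=C(Br)C(=O)O1 | intermediate (not isolated)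
10 | N-[2-(3,5-dibromo-2-oxo-2H-pyran-6-yl)ethyl]-4-methyl-N-[(trimethylsilyl)ethynyl]benzenesulfonamide | Cc1ccc(cc1)S(=O)(=O)N(C#C[Si](C)(C)C)CCC1=C(Br)C=C(Br)C(=O)O1 | intermediate (not isolated)
11 | N-[2-(3,5-dibromo-2-oxo-2H-pyran-6-yl)ethyl]-N-ethynyl-4-methylbenzenesulfonamide (3,5-dibromo-6-[2-(N-ethynyl-N-tosylamino)ethyl]-2H-pyran-2-one) | Cc1ccc(cc1)S(=O)(=O)N(C#C)CCC1=C(Br)C=C(Br)C(=O)O1 | intermediate
12 | bridged [4+2] adduct of 11: 2-oxabicyclo[2.2.2]octa-5,7-dien-3-one with Br on the C4 bridgehead and on C8, the N-tosylpyrrolidine ring fused across bridgehead C1 and alkene carbon C6 (racemic) | Cc1ccc(cc1)S(=O)(=O)N1CCC23OC(=O)C(Br)(C=C12)C=C3Br | intermediate (not isolated)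
13 | 4,6-dibromo-1-tosylindoline (4,6-dibromo-1-(4-methylphenyl)sulfonyl-2,3-dihydro-1H-indole) | Cc1ccc(cc1)S(=O)(=O)N1CCc2c(Br)cc(Br)cc21 | intermediate
14 | 4,6-dibromo-1-tosyl-1H-indole | Cc1ccc(cc1)S(=O)(=O)n1ccc2c(Br)cc(Br)cc21 | intermediate
15 | (4,6-dibromo-1-tosyl-1H-indol-2-yl)magnesium chloride (LiCl complex) | Cc1ccc(cc1)S(=O)(=O)n1c([Mg]Cl)cc2c(Br)cc(Br)cc21 | intermediate (not isolated)
16 | 2,4,6-tribromo-1-tosyl-1H-indole | Cc1ccc(cc1)S(=O)(=O)n1c(Br)cc2c(Br)cc(Br)cc21 | intermediate
17 | 2,4,6-tribromo-1H-indole | Brc1cc(Br)c2cc(Br)[nH]c2c1 | target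

**Count**

Total steps: 9. Longest linear sequence: 9 steps (1 → 17).

**Steps most likely to fail**

Step 6 (key step). The terminal ynamide may degrade by hydration or oligomerisation faster than it cyclises, because the tether forces the cycloaddition into the polarity-mismatched orientation. The fallback sets out from 11 and keeps the same two ring-forming bonds but uses an alkene dienophile, with the missing unsaturation supplied by oxidation. Semi-hydrogenation of 11 (H2, Pd/CaCO3 poisoned with Pb(OAc)2, quinoline, EtOAc) should give the thermally robust enamide N-[2-(3,5-dibromo-2-oxo-2H-pyran-6-yl)ethyl]-N-ethenyl-4-methylbenzenesulfonamide F1. Heating F1 in toluene at 110–130 °C should give the bridged bicyclic lactone F2 by intramolecular cycloaddition of the electron-rich alkene to the dibromopyrone. Further heating to about 180 °C should expel carbon dioxide to give 4,6-dibromo-1-tosyl-2,3,7,7a-tetrahydro-1H-indole F3. DDQ at room temperature should aromatise the cyclohexadiene, and the route is rejoined at 13.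

Step 8. Deprotonation at C5–H between the two bromines (or at C7) may compete with the directed C2 metalation, and bromine positions may scramble in the metalated arene. The fallback sets out from 14 and avoids organometallic intermediates by passing through the lactam oxidation level. Cs2CO3 in THF/MeOH should remove the tosyl group to give 4,6-dibromo-1H-indole F4. Pyridinium tribromide in t-BuOH/H2O should oxidise it to 3,3,4,6-tetrabromoindolin-2-one F5. Zn in AcOH should reduce the geminal dibromide to 4,6-dibromoindolin-2-one F6. POBr3 with imidazole in 1,2-dichloroethane at 80 °C should convert the lactam into the 2-bromoindole, which is 17 itself.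

Step 5. The electrophilic dibromopyrone may be attacked or opened while the amide anion and then fluoride are present, and the alkylidene carbene may be lost to insertion instead of the silyl shift. The fallback sets out from 7 and forms the N–C(sp) bond by copper-catalysed coupling under a weak heterogeneous base. (Bromoethynyl)triisopropylsilane, CuSO4·5H2O (10 mol %), 1,10-phenanthroline and K3PO4 in toluene at 65 °C should give N-[2-(3,5-dibromo-2-oxo-2H-pyran-6-yl)ethyl]-4-methyl-N-[(triisopropylsilyl)ethynyl]benzenesulfonamide F7. Bu4NF buffered with AcOH in THF at 0 °C should then remove the silyl group, and the route is rejoined at 11.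

**Further compounds**

F1 | step 6 | N-[2-(3,5-dibromo-2-oxo-2H-pyran-6-yl)ethyl]-N-ethenyl-4-methylbenzenesulfonamide | Cc1ccc(cc1)S(=O)(=O)N(C=C)CCC1=C(Br)C=C(Br)C(=O)O1
F2 | step 6 | bridged [4+2] adduct of F1: 2-oxabicyclo[2.2.2]oct-7-en-3-one with Br on the C4 bridgehead and on C8, N-tosylpyrrolidine ring fused across C1 and C6 (racemic, mixture of C6 epimers) | Cc1ccc(cc1)S(=O)(=O)N1CCC23OC(=O)C(Br)(CC12)C=C3Br
F3 | step 6 | 4,6-dibromo-1-tosyl-2,3,7,7a-tetrahydro-1H-indole (racemic) | Cc1ccc(cc1)S(=O)(=O)N1CCC2=C(Br)C=C(Br)CC12
F4 | step 8 | 4,6-dibromo-1H-indole | Brc1cc(Br)c2cc[nH]c2c1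
F5 | step 8 | 3,3,4,6-tetrabromoindolin-2-one | O=C1Nc2cc(Br)cc(Br)c2C1(Br)Br
F6 | step 8 | 4,6-dibromoindolin-2-one | O=C1Cc2c(Br)cc(Br)cc2N1
F7 | step 5 | N-[2-(3,5-dibromo-2-oxo-2H-pyran-6-yl)ethyl]-4-methyl-N-[(triisopropylsilyl)ethynyl]benzenesulfonamide | Cc1ccc(cc1)S(=O)(=O)N(C#C[Si](C(C)C)(C(C)C)C(C)C)CCC1=C(Br)C=C(Br)C(=O)O1
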